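**Retrosynthetic overview**
1. Ring B and the spiro centre are formed last, by a bromonium-induced 6-endo cation–olefin cyclization of a monocyclic (Z)-alkylidenecyclohexyl acetate (C6–C11 bond); the C7 cation is trapped by the C5 acetate, which sets C6, C7 and C10.
2. The C7–C8 bond comes from a Negishi coupling of a tetrasubstituted alkenyl iodide with homoprenylzinc bromide; the ring A bromochloride is installed before that, by hydroxyl-directed bromochlorination.
3. Ring A is formed first, by ring-closing metathesis (C2=C3) of an allyl/2-methylallyl dienol.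
4. The alkene geometry comes from hydroxyl-directed anti-carbomagnesiation and iodination of a propargylic alcohol (C1–C6 bond).
5. C5, the only reagent-controlled stereocentre, comes from a Keck methallylation of but-2-ynal (C4–C5 bond).

Assumption: compounds 1, 2, 4 and 9 are bought; the spiro compounds use chamigrane numbering (C1–C5 ring A, C6 spiro carbon, C7–C11 ring B), the monocycles use the ring locants of their names. The route is a proposal and has not been run; the facial selectivities in steps 4 and 7 rest on conformational arguments.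

**Step 1**
Reactants: 1 but-2-ynal; 2 tributyl(2-methylprop-2-en-1-yl)stannane
Product: 3 (4R)-2-methylhept-1-en-5-yn-4-ol
Conditions: (R)-BINOL (20 mol %), Ti(OiPr)4 (10 mol %), 4 Å MS, CH2Cl2, −20 °C, 48 h; aq. NaHCO3
Reagents that add atoms: none
Why: Keck asymmetric allylation, in which the (R)-BINOL–titanium Lewis acid exposes the Re face of the ynal to the allylstannane and so sets the carbinol centre as R (the later C5).

**Step 2**
Reactants: 3 (4R)-2-methylhept-1-en-5-yn-4-ol; 4 allylmagnesium bromide
Product: 6 (2Z,4R)-2-iodo-6-methyl-3-(prop-2-en-1-yl)hepta-2,6-dien-4-ol, via cyclic alkenylmagnesium alkoxide 5 (not isolated)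
Conditions: 4 (3 equiv), CuI (10 mol %), THF/Et2O, −20 → 25 °C; then I2, −78 → 0 °C; aq. NH4Cl/Na2S2O3
Reagents that add atoms: iodine, [I][I]
Why: Hydroxyl-directed anti-carbomagnesiation puts allyl on the alkyne carbon next to the carbinol and magnesium on the distal carbon, trans to allyl, inside a five-membered alkoxide chelate, and iodinolysis with retention fixes the tetrasubstituted alkene as Z (iodine cis to the carbinol carbon) without touching the carbinol centre.

**Step 3**
Reactants: 6 (2Z,4R)-2-iodo-6-methyl-3-(prop-2-en-1-yl)hepta-2,6-dien-4-ol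
Product: 7 (1R,6Z)-6-(1-iodoethylidene)-3-methylcyclohex-3-en-1-ol
Conditions: second-generation Grubbs catalyst, RuCl2(=CHPh)(H2IMes)(PCy3) (3 mol %), CH2Cl2 (0.01 M), 40 °C
Reagents that add atoms: none
Why: Ring-closing metathesis of the allyl and 2-methylallyl groups closes ring A with its trisubstituted alkene, while the tetrasubstituted iodoalkene is inert and no stereocentre is involved.

**Step 4**
Reactants: 7 (1R,6Z)-6-(1-iodoethylidene)-3-methylcyclohex-3-en-1-ol
Product: 8 (1R,2Z,4S,5S)-4-bromo-5-chloro-2-(1-iodoethylidene)-5-methylcyclohexan-1-ol (Cl cis and Br trans to OH)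
Conditions: NBS (1.1 equiv), ClTi(OiPr)3 (1.2 equiv), hexanes/CH2Cl2, −20 °C; aq. NaHCO3
Reagents that add atoms: N-bromosuccinimide, O=C1CCC(=O)N1Br; chlorotitanium triisopropoxide, CC(C)O[Ti](Cl)(OC(C)C)OC(C)C
Why: Electrophilic anti bromochlorination with Markovnikov regiochemistry, in which A(1,3) strain against the cis iodine holds the hydroxyl axial, its titanium alkoxide delivers chloride to the tertiary carbon on the hydroxyl face and the bromonium ion sits on the opposite face (trans-diaxial opening), giving 4S,5S.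

**Step 5**
Reactants: 8 (1R,2Z,4S,5S)-4-bromo-5-chloro-2-(1-iodoethylidene)-5-methylcyclohexan-1-ol; 9 5-bromo-2-methylpent-2-ene
Product: 12 (1R,2Z,4S,5S)-4-bromo-5-chloro-5-methyl-2-(6-methylhept-5-en-2-ylidene)cyclohexan-1-ol, via (4-methylpent-3-en-1-yl)magnesium bromide 10 (not isolated), via (4-methylpent-3-en-1-yl)zinc bromide 11 (not isolated)
Conditions: 9, Mg, THF, 25 °C; ZnBr2, THF, 0 °C; then 8 (0.33 equiv), PdCl2(dppf) (5 mol %), THF, 40 °C
Reagents that add atoms: none
Why: Negishi cross-coupling, in which zerovalent palladium inserts into the alkenyl C–I bond far faster than into the hindered alkyl C–Br and C–Cl bonds and the alkene geometry is retained, so the new chain is cis to the carbinol carbon (Z) and no stereocentre changes.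

**Step 6**
Reactants: 12 (1R,2Z,4S,5S)-4-bromo-5-chloro-5-methyl-2-(6-methylhept-5-en-2-ylidene)cyclohexan-1-ol
Product: 13 (1R,2Z,4S,5S)-4-bromo-5-chloro-5-methyl-2-(6-methylhept-5-en-2-ylidene)cyclohexyl acetate
Conditions: Ac2O, DMAP (10 mol %), pyridine, CH2Cl2, 0 → 25 °C
Reagents that add atoms: acetic anhydride, CC(=O)OC(C)=O
Why: DMAP-catalysed acylation of the only hydroxyl group, with retention at the carbinol carbon because its C–O bond is not broken.

**Step 7**
Reactants: 13 (1R,2Z,4S,5S)-4-bromo-5-chloro-5-methyl-2-(6-methylhept-5-en-2-ylidene)cyclohexyl acetate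
Product: 15 (2S,3S,5R,6R,7R,10R)-2,10-dibromo-3-chloro-7-hydroxychamigran-5-yl acetate (= 2,10-dibromo-3-chloro-7-hydroxy-3,7,11,11-tetramethylspiro[5.5]undecan-5-yl acetate, chamigrane numbering), via bridged acetoxonium ion 14 (not isolated)
Conditions: BDSB (Et2SBr·SbBrCl5, 1.1 equiv), MeNO2, −25 °C, 10 min; then H2O, 0 °C
Reagents that add atoms: BDSB (bromodiethylsulfonium bromopentachloroantimonate), CC[S+](Br)CC.Cl[Sb-](Cl)(Cl)(Cl)(Cl)Br; water, O
Why: Bromonium-induced cation–olefin cyclization (6-endo, chair transition state, anti addition across both alkenes), in which C6 attacks the tertiary bromonium carbon on the face away from the C5 acetate, the Z geometry places C5 axial and C1 equatorial on ring B with bromine equatorial, and the acetate carbonyl traps the C7 cation anti to the new C6–C11 bond, so that hydrolysis of the acetoxonium ion gives the 6R,7R,10R product with the acetyl left on the secondary O5.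

**Compound list**
1 | but-2-ynal | CC#CC=O | starting material
2 | tributyl(2-methylprop-2-en-1-yl)stannane | CCCC[Sn](CCCC)(CCCC)CC(C)=C | starting material
3 | (4R)-2-methylhept-1-en-5-yn-4-ol | O[C@@H](C#CC)CC(C)=C | intermediate
4 | allylmagnesium bromide (prop-2-en-1-ylmagnesium bromide) | C=CC[Mg]Br | starting material
5 | (5R)-3-methyl-5-(2-methylprop-2-en-1-yl)-4-(prop-2-en-1-yl)-2,5-dihydro-1,2-oxamagnesole (cyclic alkenylmagnesium alkoxide) | CC1=C(CC=C)[C@@H](CC(C)=C)O[Mg]1 | intermediate
6 | (2Z,4R)-2-iodo-6-methyl-3-(prop-2-en-1-yl)hepta-2,6-dien-4-ol | O[C@@H](/C(CC=C)=C(/C)I)CC(C)=C | intermediate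
7 | (1R,6Z)-6-(1-iodoethylidene)-3-methylcyclohex-3-en-1-ol | O[C@@H]1CC(C)=CC\C1=C(/C)I | intermediate
8 | (1R,2Z,4S,5S)-4-bromo-5-chloro-2-(1-iodoethylidene)-5-methylcyclohexan-1-ol | O[C@@H]1C[C@](C)(Cl)[C@@H](Br)C\C1=C(/C)I | intermediate
9 | 5-bromo-2-methylpent-2-ene | CC(C)=CCCBr | starting material
10 | (4-methylpent-3-en-1-yl)magnesium bromide | CC(C)=CCC[Mg]Br | intermediate
11 | (4-methylpent-3-en-1-yl)zinc bromide | CC(C)=CCC[Zn]Br | intermediate
12 | (1R,2Z,4S,5S)-4-bromo-5-chloro-5-methyl-2-(6-methylhept-5-en-2-ylidene)cyclohexan-1-ol | O[C@@H]1C[C@](C)(Cl)[C@@H](Br)C\C1=C(/C)CCC=C(C)C | intermediate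
13 | (1R,2Z,4S,5S)-4-bromo-5-chloro-5-methyl-2-(6-methylhept-5-en-2-ylidene)cyclohexyl acetate | CC(=O)O[C@@H]1C[C@](C)(Cl)[C@@H](Br)C\C1=C(/C)CCC=C(C)C | intermediate
14 | O5,O7-bridged 2-methyl-1,3-dioxan-2-ylium (acetoxonium) bromopentachloroantimonate of (2S,3S,5R,6R,7R,10R)-2,10-dibromo-3-chlorochamigrane-5,7-diol | C[C+]1O[C@@H]2C[C@](C)(Cl)[C@@H](Br)C[C@@]23C(C)(C)[C@H](Br)CC[C@@]3(C)O1.Cl[Sb-](Cl)(Cl)(Cl)(Cl)Br | intermediate
15 | (2S,3S,5R,6R,7R,10R)-2,10-dibromo-3-chloro-7-hydroxychamigran-5-yl acetate | CC(=O)O[C@@H]1C[C@](C)(Cl)[C@@H](Br)C[C@@]12C(C)(C)[C@H](Br)CC[C@@]2(C)O | target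

**Total step count:** 7
**Longest linear sequence:** 7 steps (1 → 3 → 6 → 7 → 8 → 12 → 13 → 15)

**Three steps most likely to fail**

1. Step 7. The bromine donor cannot choose the face of the remote prenyl alkene, so at most half of the bromonium ions match the acetate-controlled chair, and the tetrasubstituted alkene may also be attacked. The fallback sets out from 13 and comes back at 15. Hg(OTf)2·PhNMe2 in MeNO2 at −20 °C, followed by aqueous NaCl, forms the mercurinium ion reversibly, so only the matched chair cyclizes, with the acetate terminating as before; this gives (2S,3S,5R,6R,7R,10R)-2-bromo-3-chloro-10-(chloromercurio)-7-hydroxychamigran-5-yl acetate F1. Br2/LiBr in pyridine under O2 at 0 °C then replaces mercury by bromine with retention and gives 15.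

2. Step 5. The alkenyl iodide is tetrasubstituted, and the vicinal bromochloride may be reduced to the alkene by zerovalent palladium or by the zinc reagent. The fallback sets out from 7 and comes back at 12. The zinc reagent 11 is coupled with the halogen-free iodide 7 under the same PdCl2(dppf) catalysis to give (1R,6Z)-3-methyl-6-(6-methylhept-5-en-2-ylidene)cyclohex-3-en-1-ol F2. The hydroxyl-directed bromochlorination (NBS, ClTi(OiPr)3, −20 °C) is then run on F2, relying on titanium-alkoxide delivery to pick the ring alkene over the prenyl alkene, and gives 12.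

3. Step 4. The titanium reagent may attack the allylic iodoalkene instead, or chloride may add with the wrong regio- or facial sense. The fallback sets out from 7 and comes back at 13. NBS in THF/H2O gives the bromohydrin (1S,3R,4Z,6S)-6-bromo-4-(1-iodoethylidene)-1-methylcyclohexane-1,3-diol F3 (water at the tertiary carbon, anti to bromine). Ac2O/pyridine acetylates only the secondary hydroxyl and gives (1R,2Z,4S,5S)-4-bromo-5-hydroxy-2-(1-iodoethylidene)-5-methylcyclohexyl acetate F4. SOCl2/pyridine exchanges the tertiary hydroxyl for chloride with retention, through the bromonium ion opened by the anti bromine, and gives (1R,2Z,4S,5S)-4-bromo-5-chloro-2-(1-iodoethylidene)-5-methylcyclohexyl acetate F5. Negishi coupling of F5 with 11, as in step 5, gives 13.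

**Further compounds**
F1 | step 7 | (2S,3S,5R,6R,7R,10R)-2-bromo-3-chloro-10-(chloromercurio)-7-hydroxychamigran-5-yl acetate | CC(=O)O[C@@H]1C[C@](C)(Cl)[C@@H](Br)C[C@@]12C(C)(C)[C@H]([Hg]Cl)CC[C@@]2(C)O
F2 | step 5 | (1R,6Z)-3-methyl-6-(6-methylhept-5-en-2-ylidene)cyclohex-3-en-1-ol | O[C@@H]1CC(C)=CC\C1=C(/C)CCC=C(C)C
F3 | step 4 | (1S,3R,4Z,6S)-6-bromo-4-(1-iodoethylidene)-1-methylcyclohexane-1,3-diol | O[C@@H]1C[C@](C)(O)[C@@H](Br)C\C1=C(/C)I
F4 | step 4 | (1R,2Z,4S,5S)-4-bromo-5-hydroxy-2-(1-iodoethylidene)-5-methylcyclohexyl acetate | CC(=O)O[C@@H]1C[C@](C)(O)[C@@H](Br)C\C1=C(/C)I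
F5 | step 4 | (1R,2Z,4S,5S)-4-bromo-5-chloro-2-(1-iodoethylidene)-5-methylcyclohexyl acetate | CC(=O)O[C@@H]1C[C@](C)(Cl)[C@@H](Br)C\C1=C(/C)I
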